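**Retrosynthetic overview**
- Target ⇐ chelation-controlled reduction of the 6-ketone ⇐ oxidation of the 6-epi epoxy alcohol ⇐ Mitsunobu esterification at C8 (inversion) ⇐ hydroxyl-directed epoxidation of a (1(10)Z,4E)-germacradiene-6,8-diol.
- Ten-membered ring ⇐ thermal cycloreversion of a tricyclo[4.4.0.0^{2,5}]decane diol (cleaves C5–C10 and C1–C4); the deliberately "wrong" all-equatorial 6α,8α-diol decides which alkene becomes E.
- C8–O ⇐ iridium silyl relay from the C6 ketone (hydrosilylation, γ-C–H silylation, oxidation).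
- C4–C5 and C1–C10 ⇐ [2+2] photocycloaddition of (S)-piperitone with 1-methylcyclobutene; (S)-piperitone ⇐ (−)-menthone.
- Ring order: cyclohexane (bought) → cyclobutane (photoadduct) → cyclodecadiene (cycloreversion) → epoxide.

Assumption: the SMILES is read literally (C1=C10 is Z with C2 and C9 cis, trans-4,5-epoxide, 4R,5R,6R,7S,8R); germacrane numbering is used for all intermediates, β is the face of the C7 isopropyl group, and isomenthone-free (−)-menthone and 1-methylcyclobutene are taken as purchasable.

**Route**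

Step 1
Reactants: 1 (−)-menthone
Product: 3 (S)-(+)-piperitone, via trimethylsilyl enol ether 2 (not isolated)
Conditions: LiN(iPr)2, Me3SiCl, THF, −78 °C; then Pd(OAc)2 (10 mol %), O2 (1 atm), DMSO, 25 °C
Reagents that add atoms: none
Why: Kinetic deprotonation occurs at the ring CH2 and Saegusa–Ito dehydrogenation of the silyl enol ether places the alkene toward the methyl-bearing carbon, so the isopropyl-bearing stereocentre (the only one bought, later C7) is never enolised.

Step 2
Reactants: 3 (S)-(+)-piperitone; 4 1-methylcyclobutene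
Product: 5 cis-anti-cis head-to-head tricyclic ketone (cyclobutane α, trans to the 7β-isopropyl group)
Conditions: hν (350 nm, Pyrex), 4 (5 equiv), CH2Cl2, −40 °C; chromatography, no base
Reagents that add atoms: none
Why: Enone–alkene [2+2] photocycloaddition through the enone triplet forms C4–C5 and C1–C10; the two methyl-bearing carbons avoid each other (head-to-head), and the cyclobutene adds to the face opposite the isopropyl group and closes cis-anti-cis, so C5, C10, C4 and C1 are set from C7.

Step 3
Reactants: 5 tricyclic ketone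
Product: 8 tricyclic 6α,8α-diol, via diethyl(hydrido)silyl ether 6 (not isolated), via oxasilolane 7 (not isolated)
Conditions: Et2SiH2 (1.5 equiv), [Ir(cod)OMe]2 (0.5 mol %), THF, 25–50 °C; evaporate; [Ir(cod)OMe]2 (2 mol %), 3,4,7,8-tetramethyl-1,10-phenanthroline (5 mol %), norbornene (1.2 equiv), THF, 100 °C; then KHCO3, 30% H2O2, THF/MeOH, 50 °C
Reagents that add atoms: hydrogen peroxide, OO
Why: Proposed new method: a ketone-started iridium silyl relay on a bicyclo[2.2.0]hexane-fused, neopentylic ketone — hydrosilylation delivers hydride to the convex β face because the C4 methyl sits under the carbonyl on the α face, the resulting 6α Si–H ether is inserted by the phenanthroline-ligated iridium silyl species into the only secondary C–H that closes a five-membered oxasilolane (C8–Hα, cis-1,3 to O6; tertiary C–H bonds and the six-ring path to the C4 methyl are disfavoured), and stereoretentive Tamao–Fleming oxidation gives the cis-1,3-diol; the closest known reaction is iridium-catalysed silyl-ether-directed γ-C–H silylation/oxidation of simple alcohols and ketones to 1,3-diols, which has not been shown on a strained bicyclo[2.2.0]hexane, on a ring that must flip to an isopropyl-axial half-chair to reach the C–H bond, or against a primary δ-C–H held next to the directing oxygen.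

Step 4
Reactants: 8 tricyclic 6α,8α-diol
Product: 9 (1(10)Z,4E)-germacra-1(10),4-diene-6α,8α-diol
Conditions: PhMe (0.01 M), 180 °C, sealed silylated glass tube, about 1 h
Reagents that add atoms: none
Why: Thermal cycloreversion of the bicyclo[2.2.0]hexane (formal [σ2s+σ2a] through a chair cyclohexane-1,4-diyl) is the known route from such photoadducts to cis,trans-cyclodeca-1,5-dienes; here only the chair with 6-OH, 7-iPr and 8-OH all equatorial is populated, and in it C6 is equatorial and C9 axial on the diyl ring, so C4=C5 forms E and C1=C10 forms Z.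

Step 5
Reactants: 9 diene diol
Product: 10 (1(10)Z)-4α,5β-epoxygermacr-1(10)-ene-6α,8α-diol (threo epoxy alcohol)
Conditions: VO(acac)2 (3 mol %), tBuOOH (1.1 equiv), 2,6-lutidine (10 mol %), CH2Cl2, 0 °C
Reagents that add atoms: tert-butyl hydroperoxide, CC(C)(C)OO
Why: Hydroxyl-directed vanadium epoxidation of the allylic alcohol outpaces the isolated C1=C10 bond, and with H-6 eclipsing the cis C4 methyl (A(1,3) strain) oxygen is delivered on the 6α-OH face to give the threo epoxy alcohol, which is the (4R,5R)-epoxide from the E alkene.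

Step 6
Reactants: 10 epoxy diol; 11 3,4,5-trimethoxybenzoic acid
Product: 12 (1(10)Z)-4α,5β-epoxy-6α-hydroxygermacr-1(10)-en-8β-yl 3,4,5-trimethoxybenzoate
Conditions: 11 (1.5 equiv), PPh3, DIAD, PhMe, 0 to 25 °C
Reagents that add atoms: none
Why: Mitsunobu esterification inverts C8 by SN2 (8α-OH to 8β-ester); C8 is expected to react in preference to C6 because the C6 carbinol is flanked by the epoxide carbon, which retards SN2 inductively and sterically.

Step 7
Reactants: 12 6α-hydroxy epoxy ester
Product: 13 (1(10)Z)-4α,5β-epoxy-6-oxogermacr-1(10)-en-8β-yl 3,4,5-trimethoxybenzoate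
Conditions: Dess–Martin periodinane, pyridine, CH2Cl2, 0 °C
Reagents that add atoms: none
Why: Dess–Martin oxidation of the only free alcohol under buffered conditions spares the epoxide, ester and alkene and removes the 6α centre once it has gated step 4 and directed step 5.

Step 8
Reactants: 13 epoxy ketone
Product: 14 target, (1(10)Z,4R,5R,6R,7S,8R)-4,5-epoxy-6-hydroxygermacr-1(10)-en-8-yl 3,4,5-trimethoxybenzoate
Conditions: Zn(BH4)2, Et2O, −20 °C; aqueous NH4Cl
Reagents that add atoms: none
Why: Chelation-controlled reduction of an α,β-epoxy ketone, with zinc bridging the ketone and epoxide oxygens and hydride attacking anti to C4, gives the erythro epoxy alcohol (6β, 6R) and leaves the ester and epoxide untouched.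

**Compound list**
1 | (−)-menthone, (2S,5R)-5-methyl-2-(propan-2-yl)cyclohexan-1-one | CC(C)[C@@H]1CC[C@@H](C)CC1=O | starting material
2 | trimethyl{[(3R,6S)-3-methyl-6-(propan-2-yl)cyclohex-1-en-1-yl]oxy}silane | C[Si](C)(C)OC1=C[C@H](C)CC[C@H]1C(C)C | intermediate
3 | (S)-(+)-piperitone, (6S)-3-methyl-6-(propan-2-yl)cyclohex-2-en-1-one | O=C1C=C(C)CC[C@H]1C(C)C | intermediate
4 | 1-methylcyclobut-1-ene | CC1=CCC1 | starting material
5 | 1,5-dimethyl-8-(propan-2-yl)tricyclo[4.4.0.0^{2,5}]decan-7-one; cis-anti-cis; germacrane C5–C10 and C1–C4 bonds, C4 and C1 α, 10-Me and H-5 β, 7β-iPr | C1C[C@@]2(C)[C@@H]3CC[C@]3(C)[C@H]2C(=O)[C@@H]1C(C)C | intermediate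
6 | 6α-diethyl(hydrido)silyl ether of the alcohol from 5 | C1C[C@@]2(C)[C@@H]3CC[C@]3(C)[C@H]2[C@@H](O[SiH](CC)CC)[C@@H]1C(C)C | intermediate
7 | oxasilolane, 6α-O–SiEt2–C8α bridge on the tricycle | [C@H]14C[C@@]2(C)[C@@H]3CC[C@]3(C)[C@H]2[C@@H](O[Si]4(CC)CC)[C@@H]1C(C)C | intermediate
8 | 1,5-dimethyl-8-(propan-2-yl)tricyclo[4.4.0.0^{2,5}]decane-7,9-diol; 6α,8α-diol, both OH cis to the cyclobutane and trans to 7β-iPr | O[C@H]1C[C@@]2(C)[C@@H]3CC[C@]3(C)[C@H]2[C@@H](O)[C@@H]1C(C)C | intermediate
9 | (1(10)Z,4E)-germacra-1(10),4-diene-6α,8α-diol | O[C@H]1C/C(C)=C\CC/C(C)=C/[C@@H](O)[C@@H]1C(C)C | intermediate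
10 | (1(10)Z)-4α,5β-epoxygermacr-1(10)-ene-6α,8α-diol, (4R,5R)-epoxide | O[C@H]1C/C(C)=C\CC[C@@]2(C)O[C@@H]2[C@@H](O)[C@@H]1C(C)C | intermediate
11 | 3,4,5-trimethoxybenzoic acid | COc1cc(C(=O)O)cc(OC)c1OC | starting material
12 | (1(10)Z)-4α,5β-epoxy-6α-hydroxygermacr-1(10)-en-8β-yl 3,4,5-trimethoxybenzoate | COc1cc(C(=O)O[C@@H]2C/C(C)=C\CC[C@@]3(C)O[C@@H]3[C@@H](O)[C@@H]2C(C)C)cc(OC)c1OC | intermediate
13 | (1(10)Z)-4α,5β-epoxy-6-oxogermacr-1(10)-en-8β-yl 3,4,5-trimethoxybenzoate | COc1cc(C(=O)O[C@@H]2C/C(C)=C\CC[C@@]3(C)O[C@@H]3C(=O)[C@@H]2C(C)C)cc(OC)c1OC | intermediate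
14 | (1(10)Z,4R,5R,6R,7S,8R)-4,5-epoxy-6-hydroxygermacr-1(10)-en-8-yl 3,4,5-trimethoxybenzoate (6β-OH, 8β-ester) | COc1cc(C(=O)O[C@@H]2C/C(C)=C\CC[C@@]3(C)O[C@@H]3[C@H](O)[C@@H]2C(C)C)cc(OC)c1OC | target

**Step count and risks**
Total steps: 8. Longest linear sequence: 8 (from 1).

The three steps most likely to fail:

Step 3 (the proposed new relay). It may stop at the silyl ether, silylate the C4 methyl instead of C8, or open the strained ring on iridium. The fallback is known oxime-directed palladium C–H acetoxylation, setting out from ketone 5. NH2OH·HCl in pyridine gives the oxime F1. Pd(OAc)2 (5 mol %) with PhI(OAc)2 in AcOH/Ac2O at 80 °C acetylates the oxime in situ and acetoxylates the equatorial β-C–H at C8 through a five-membered palladacycle, giving the 8α-acetoxy O-acetyl oxime F2. K2CO3/MeOH followed by aqueous NaHSO3 releases the 8α-hydroxy ketone F3. NaBH4 in MeOH attacks from the convex face and the sequence comes back to the route at diol 8.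

Step 4 (cycloreversion). Prolonged heating in solution may let the product go on to a Cope rearrangement, and the free diol may not survive; if the diyl cleaves before reaching the chair the E,E isomer forms, which this fallback would not correct. The fallback sets out from diol 8. Me3SiOTf and 2,6-lutidine give the bis(trimethylsilyl) ether F4. Flash vacuum pyrolysis (quartz tube, 450 °C, 0.01 Torr, millisecond contact time) keeps both bulkier silyloxy groups equatorial and removes the product before it can rearrange, giving the diene bis(silyl ether) F5. K2CO3/MeOH comes back to the route at diene diol 9.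

Step 6 (Mitsunobu at C8). The acid is weak and electron-rich, the carbinol is hindered, and the C6 epoxy carbinol may compete. The fallback sets out from epoxy diol 10. Mitsunobu reaction with excess 4-nitrobenzoic acid (PPh3, DIAD, PhMe) inverts both carbinols, as epoxy alcohols are standard substrates, giving the 6β,8β-bis(4-nitrobenzoate) F6. K2CO3/MeOH at 0 °C gives the all-cis epoxy diol F7. Acylation of the less hindered 8β-OH with 3,4,5-trimethoxybenzoyl chloride F8 (from 11 and (COCl)2), Et3N and DMAP at −20 °C comes back to the route at target 14, so steps 7 and 8 are not needed.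

**Further compounds**
F1 | step 3 | oxime of tricyclic ketone 5 (E/Z mixture at C=N) | C1C[C@@]2(C)[C@@H]3CC[C@]3(C)[C@H]2C(=NO)[C@@H]1C(C)C
F2 | step 3 | 8α-acetoxy O-acetyl oxime of 5 (E/Z mixture at C=N) | CC(=O)O[C@H]1C[C@@]2(C)[C@@H]3CC[C@]3(C)[C@H]2C(=NOC(C)=O)[C@@H]1C(C)C
F3 | step 3 | 8α-hydroxy tricyclic ketone | O[C@H]1C[C@@]2(C)[C@@H]3CC[C@]3(C)[C@H]2C(=O)[C@@H]1C(C)C
F4 | step 4 | bis(trimethylsilyl) ether of diol 8 | C[Si](C)(C)O[C@H]1C[C@@]2(C)[C@@H]3CC[C@]3(C)[C@H]2[C@@H](O[Si](C)(C)C)[C@@H]1C(C)C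
F5 | step 4 | bis(trimethylsilyl) ether of diene diol 9 | C[Si](C)(C)O[C@H]1C/C(C)=C\CC/C(C)=C/[C@@H](O[Si](C)(C)C)[C@@H]1C(C)C
F6 | step 6 | (1(10)Z)-4α,5β-epoxygermacr-1(10)-ene-6β,8β-diyl bis(4-nitrobenzoate) | O=C(O[C@@H]1C/C(C)=C\CC[C@@]2(C)O[C@@H]2[C@H](OC(=O)c3ccc(cc3)[N+](=O)[O-])[C@@H]1C(C)C)c4ccc(cc4)[N+](=O)[O-]
F7 | step 6 | (1(10)Z)-4α,5β-epoxygermacr-1(10)-ene-6β,8β-diol | O[C@@H]1C/C(C)=C\CC[C@@]2(C)O[C@@H]2[C@H](O)[C@@H]1C(C)C
F8 | step 6 | 3,4,5-trimethoxybenzoyl chloride | COc1cc(C(Cl)=O)cc(OC)c1OC
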